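**Overview**

- First cut: the strained spiro bond C3–C2′, which leads back to a racemic 2′-bromo homoisoflavanone. This is possible because C3 is the alpha-carbon of the C4 carbonyl in ring C and sits 1,4 to arene carbon C2′ across the benzylic CH2, so C3–C2′ is an enolate–aryl bond and C3–H stays enolisable until that bond exists.
- Second cut: C3–CH2, through the exocyclic C3=CH alkene (aldol condensation, then conjugate reduction), to 5,7-dimethoxychroman-4-one and 2-bromo-3,4-dimethoxybenzaldehyde.
- Third cuts: C4–C4a (Friedel–Crafts acylation) and O1–C2 (phenol O-alkylation) of the chromanone; the aryl C–Br and one O–CH3 of the aldehyde, back to isovanillin.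
- Forward ring order: ring C (pyranone) is closed first onto ring A, the brominated ring B is attached at C3, and the cyclobutene is closed last.
- Stereochemistry: the only stereocentre, spiro C3, is set in the last step by a chiral palladium catalyst acting on the racemic bromide through its planar enolate; afterwards C3 bears no hydrogen and cannot racemise.

Key step: step 7

Assumption: the sense of induction of the ligand in step 7 cannot be predicted; (R)-DTBM-SEGPHOS is written, and its mirror image is used instead if that is the antipode that leads to the (S) product.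

**Route**

Step 1
Reactants: 1 3,5-dimethoxyphenol; 2 3-chloropropanoic acid
Product: 3 3-(3,5-dimethoxyphenoxy)propanoic acid
Conditions: NaOH (aq, 2.2 equiv), H2O, reflux; then HCl to pH 1
Reagents that add atoms: none
Why: Williamson ether synthesis, in which the phenoxide displaces the primary chloride of the 3-chloropropanoate by SN2 and the acid is released on acidification.

Step 2
Reactants: 3 3-(3,5-dimethoxyphenoxy)propanoic acid
Product: 4 5,7-dimethoxychroman-4-one
Conditions: Eaton's reagent (P2O5 in MeSO3H), 70 °C
Reagents that add atoms: none
Why: Intramolecular Friedel–Crafts acylation onto the position ortho to the ether oxygen of a triply oxygenated arene; the two ortho positions are equivalent, so only one regioisomer can form.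

Step 3
Reactants: 5 isovanillin (3-hydroxy-4-methoxybenzaldehyde)
Product: 6 2-bromo-3-hydroxy-4-methoxybenzaldehyde
Conditions: Br2, NaOAc, Fe powder (cat.), AcOH, rt
Reagents that add atoms: bromine, BrBr
Why: Electrophilic aromatic bromination directed by the free phenol to the ortho position between OH and CHO (C2), the established outcome for isovanillin under acetate-buffered conditions.

Step 4
Reactants: 6 2-bromo-3-hydroxy-4-methoxybenzaldehyde
Product: 7 2-bromo-3,4-dimethoxybenzaldehyde
Conditions: MeI, K2CO3, DMF, rt
Reagents that add atoms: iodomethane, CI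
Why: Williamson O-methylation of the phenoxide, which leaves the aldehyde and the aryl bromide untouched.

Step 5
Reactants: 4 5,7-dimethoxychroman-4-one; 7 2-bromo-3,4-dimethoxybenzaldehyde
Product: 9 (E)-3-(2-bromo-3,4-dimethoxybenzylidene)-5,7-dimethoxychroman-4-one, via aldol adduct 8 (not isolated)
Conditions: p-TsOH·H2O (0.2 equiv), toluene, reflux, Dean–Stark
Reagents that add atoms: none
Why: Acid-catalysed crossed aldol condensation (Claisen–Schmidt type) in which only C3 of the chromanone is enolisable and dehydration should give the conjugated (E)-alkene (aryl anti to C4=O) as the thermodynamic isomer, acid being chosen because hot amine base tends to move the alkene into the ring.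

Step 6
Reactants: 9 (E)-3-(2-bromo-3,4-dimethoxybenzylidene)-5,7-dimethoxychroman-4-one
Product: 10 racemic 3-(2-bromo-3,4-dimethoxybenzyl)-5,7-dimethoxychroman-4-one
Conditions: Cu(OAc)2 (5 mol %), 1,2-bis(diphenylphosphino)benzene (5 mol %), (EtO)2MeSiH (1.2 equiv), t-BuOH (1.2 equiv), toluene, 0 °C to rt
Reagents that add atoms: none
Why: Copper hydride conjugate reduction, in which the phosphine-bound monovalent copper hydride formed from divalent copper acetate and the silane delivers hydride to the benzylic beta-carbon and t-BuOH protonates the copper enolate at C3 without facial bias (the racemate is wanted), while the aryl bromide and the electron-rich, hindered aryl ketone should not react.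

Step 7
Reactants: 10 racemic 3-(2-bromo-3,4-dimethoxybenzyl)-5,7-dimethoxychroman-4-one
Product: 11 (S)-4,5,5′,7′-tetramethoxyspiro[bicyclo[4.2.0]octa-1,3,5-triene-7,3′-chroman]-4′-one (CNP0192565.1)
Conditions: Pd2(dba)3 (2.5 mol %), (R)-DTBM-SEGPHOS (6 mol %), K3PO4 (2 equiv), degassed toluene, 90 °C
Reagents that add atoms: none
Why: Proposed new method: zerovalent palladium inserts into the C2′–Br bond, K3PO4 enolises the C4 ketone at C3, the enolate replaces bromide on divalent palladium to give the C-bound five-membered palladacycle Pd–C2′–C1′–CH2–C3 (in equilibrium with the O-bound enolate), and C(sp2)–C(sp3) reductive elimination forms C3–C2′ and returns zerovalent palladium. The closest known reactions are the Pd-catalysed enantioselective alpha-arylation of alpha-branched cyclic ketones, the intramolecular alpha-arylations that give quaternary oxindoles and indanes, and the Pd-catalysed methyl C(sp3)–H arylation of 2-bromoaryl substrates to benzocyclobutenes, which ends in reductive elimination from the same kind of aryl–alkyl palladacycle; an enolate arylation that closes a four-membered ring has not been shown. The cyclobutene closes in a formal 4-exo-trig sense (enolate carbon onto the arene carbon that carried bromine), in practice by contraction of the five-membered palladacycle. The spiro stereocentre C3 is set by the chiral bisphosphine on palladium: both enantiomers of 10 give the same planar enolate, the diastereomeric palladium enolates should interconvert faster than they eliminate (Curtin–Hammett), and the product has no alpha-hydrogen, so it cannot racemise. The step needs enantioface selection at C3 and C–C bond formation in preference to beta-hydride loss from C2–H; these are secured by the acidic C3–H (a mild base suffices), by the bromine that fixes the site between the methoxy group and the benzylic carbon, and by a bulky chelating ligand that leaves no open site on palladium and accelerates reductive elimination.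

**Compound list**

1 | 3,5-dimethoxyphenol | COc1cc(O)cc(OC)c1 | starting material
2 | 3-chloropropanoic acid | OC(=O)CCCl | starting material
3 | 3-(3,5-dimethoxyphenoxy)propanoic acid | COc1cc(OC)cc(OCCC(=O)O)c1 | intermediate
4 | 5,7-dimethoxychroman-4-one | COc1cc(OC)c2c(c1)OCCC2=O | intermediate
5 | isovanillin (3-hydroxy-4-methoxybenzaldehyde) | COc1ccc(C=O)cc1O | starting material
6 | 2-bromo-3-hydroxy-4-methoxybenzaldehyde | COc1ccc(C=O)c(Br)c1O | intermediate
7 | 2-bromo-3,4-dimethoxybenzaldehyde | COc1ccc(C=O)c(Br)c1OC | intermediate
8 | 3-[(2-bromo-3,4-dimethoxyphenyl)(hydroxy)methyl]-5,7-dimethoxychroman-4-one (aldol adduct, mixture of diastereomers, not isolated) | COc1cc(OC)c2c(c1)OCC(C(O)c1ccc(OC)c(OC)c1Br)C2=O | intermediate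
9 | (E)-3-(2-bromo-3,4-dimethoxybenzylidene)-5,7-dimethoxychroman-4-one | COc1cc(OC)c2c(c1)OC/C(=C\c1ccc(OC)c(OC)c1Br)C2=O | intermediate
10 | racemic 3-(2-bromo-3,4-dimethoxybenzyl)-5,7-dimethoxychroman-4-one | COc1cc(OC)c2c(c1)OCC(Cc1ccc(OC)c(OC)c1Br)C2=O | intermediate
11 | (S)-4,5,5′,7′-tetramethoxyspiro[bicyclo[4.2.0]octa-1,3,5-triene-7,3′-chroman]-4′-one; chromanone C3 is the spiro atom, bonded to the cyclobutene CH2 and to the arene carbon next to a methoxy group | COc1cc(OC)c2c(c1)OC[C@@]1(Cc3ccc(OC)c(OC)c31)C2=O | target

**Step count**

Total: 7 steps. Longest linear sequence: 5 steps (steps 1, 2, 5, 6, 7 or steps 3, 4, 5, 6, 7).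

**Steps most likely to fail**

Step 7. Reductive elimination to the strained ring may be outrun by beta-hydride loss from C2–H or by reductive loss of bromine, and the facial selectivity at C3 may be poor.

The fallback uses known chemistry only. It sets out from phenol 1 and a commercial nitrile and returns at 11. The four-membered ring is closed at the other aryl–carbon bond (C1′–CH2) by the established Pd-catalysed methyl C(sp3)–H arylation, and ring C is closed last.

- Commercial 2-(2,3-dimethoxyphenyl)acetonitrile F1 is brominated para to the unhindered 3-methoxy group (NBS, MeCN, rt) to 2-(6-bromo-2,3-dimethoxyphenyl)acetonitrile F2.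
- C-Methylation (LiN(i-Pr)2, THF, −78 °C; MeI) should give 2-(6-bromo-2,3-dimethoxyphenyl)propanenitrile F3.
- A second deprotonation followed by monomeric formaldehyde should give 2-(6-bromo-2,3-dimethoxyphenyl)-3-hydroxy-2-methylpropanenitrile F4.
- Mitsunobu etherification with 1 (PPh3, DIAD, toluene, 80 °C) gives 2-(6-bromo-2,3-dimethoxyphenyl)-3-(3,5-dimethoxyphenoxy)-2-methylpropanenitrile F5.
- Methyl C–H arylation (Pd(OAc)2, P(t-Bu)3·HBF4, K2CO3, DMF, 140 °C) closes the benzocyclobutene to 7-[(3,5-dimethoxyphenoxy)methyl]-4,5-dimethoxybicyclo[4.2.0]octa-1,3,5-triene-7-carbonitrile F6.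
- Intramolecular Houben–Hoesch acylation of the phloroglucinol-type ring (ZnCl2, HCl gas, Et2O, 0 °C) gives the cyclic ketimine F7 as its hydrochloride; warm water hydrolyses it to the racemic spiro ketone F8.
- Preparative HPLC on a chiral stationary phase delivers 11.

Step 6. The hydride may over-reduce the C4 carbonyl or remove bromine, or the hindered trisubstituted enone may not be fully converted.

The fallback sets out from 9 and returns at 10. The exocyclic alkene is first moved into the ring (RhCl3·3H2O cat., EtOH, reflux) to give 3-(2-bromo-3,4-dimethoxybenzyl)-5,7-dimethoxy-4H-chromen-4-one F9. Its unsubstituted C2 then takes up hydride in a 1,4-sense (LiBH(s-Bu)3, THF, −78 °C; aqueous NH4Cl), a known way from chromones and isoflavones to the chromanones that spares aryl bromides.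

Step 1. Beta-elimination of the 3-chloropropanoate to acrylate and its hydrolysis may outrun O-alkylation, so that conversion of the phenol stays low.

The fallback sets out from 1 and returns at 3. Oxa-Michael addition of 1 to acrylonitrile (benzyltrimethylammonium hydroxide cat., neat acrylonitrile, reflux) gives 3-(3,5-dimethoxyphenoxy)propanenitrile F10, and hydrolysis of the nitrile (conc. HCl, reflux) gives acid 3.

**Further compounds**

F1 | step 7 | 2-(2,3-dimethoxyphenyl)acetonitrile (commercial) | COc1cccc(CC#N)c1OC
F2 | step 7 | 2-(6-bromo-2,3-dimethoxyphenyl)acetonitrile | COc1ccc(Br)c(CC#N)c1OC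
F3 | step 7 | racemic 2-(6-bromo-2,3-dimethoxyphenyl)propanenitrile | COc1ccc(Br)c(C(C)C#N)c1OC
F4 | step 7 | racemic 2-(6-bromo-2,3-dimethoxyphenyl)-3-hydroxy-2-methylpropanenitrile | COc1ccc(Br)c(C(C)(CO)C#N)c1OC
F5 | step 7 | racemic 2-(6-bromo-2,3-dimethoxyphenyl)-3-(3,5-dimethoxyphenoxy)-2-methylpropanenitrile | COc1cc(OC)cc(OCC(C)(C#N)c2c(Br)ccc(OC)c2OC)c1
F6 | step 7 | racemic 7-[(3,5-dimethoxyphenoxy)methyl]-4,5-dimethoxybicyclo[4.2.0]octa-1,3,5-triene-7-carbonitrile | COc1cc(OC)cc(OCC2(C#N)Cc3ccc(OC)c(OC)c32)c1
F7 | step 7 | racemic 4,5,5′,7′-tetramethoxyspiro[bicyclo[4.2.0]octa-1,3,5-triene-7,3′-chroman]-4′-imine (ketimine, hydrolysed without isolation) | COc1cc(OC)c2c(c1)OCC1(Cc3ccc(OC)c(OC)c31)C2=N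
F8 | step 7 | racemic 4,5,5′,7′-tetramethoxyspiro[bicyclo[4.2.0]octa-1,3,5-triene-7,3′-chroman]-4′-one | COc1cc(OC)c2c(c1)OCC1(Cc3ccc(OC)c(OC)c31)C2=O
F9 | step 6 | 3-(2-bromo-3,4-dimethoxybenzyl)-5,7-dimethoxy-4H-chromen-4-one | COc1cc(OC)c2c(c1)OC=C(Cc1ccc(OC)c(OC)c1Br)C2=O
F10 | step 1 | 3-(3,5-dimethoxyphenoxy)propanenitrile | COc1cc(OC)cc(OCCC#N)c1
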